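## Retrosynthetic overview

1. Polymatin A ⇐ one-pot CrCl2 (Nozaki–Hiyama) macro-allylation / translactonization of an enal tethered to a 3-(bromomethyl)-5-angeloyloxy-5,6-dihydropyran-2-one. This forms C6–C7, the ten-membered ring and both C6/C7 stereocentres; the C6 alkoxide then takes the acyl group from O9, giving the 6,12-γ-lactone and freeing 9-OH.
2. The δ-lactone "template" ⇐ RCM of a C9 2-(silyloxymethyl)acrylate onto a C7 vinyl group. It differentiates O8 from O9, locks the allyl geometry needed for the trans-lactone, and lets the angelate go on before cyclisation.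
3. C8/C9 threo-diol ⇐ Brown (Z)-γ-alkoxyallylboration of a 2-formyl-enoate (both stereocentres by reagent control).
4. 2-Formyl-enoate with the ring-cis C1=C10 geometry ⇐ Morita–Baylis–Hillman / SN2′ bromination / N-oxide oxidation from the geranyl acetate-derived aldehyde and methyl acrylate.
5. Ring order: dihydropyranone (temporary) → cyclodecadiene → γ-lactone (same pot, opens the dihydropyranone).

Assumption: geranyl acetate, methyl acrylate, allyl methoxymethyl ether, (+)-Ipc2BOMe, methyl 2-(hydroxymethyl)acrylate and angelic acid are taken as commercially available. Atom labels C1–C15 below use germacrane numbering of the target.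

## Route

**Step 1**
Reactants: 1, geranyl acetate
Product: 2, (4E)-6-acetoxy-4-methylhex-4-enal (C1 aldehyde … C6–OAc)
Conditions: O3 (1 equiv), CH2Cl2/pyridine, −78 °C; Me2S
Reagents that add atoms: ozone, [O-][O+]=O
Why: Chemoselective ozonolysis of the electron-rich distal trisubstituted alkene, the 2,3-alkene being deactivated by the allylic acetate; the 4E geometry comes from the starting material.

**Step 2**
Reactants: 2; 3, methyl acrylate
Product: 4, methyl (6E)-8-acetoxy-3-hydroxy-6-methyl-2-methylideneoct-6-enoate (racemic carbinol)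
Conditions: DABCO (1 equiv), neat, rt, 3–5 d
Reagents that add atoms: methyl acrylate, C=CC(=O)OC
Why: Morita–Baylis–Hillman reaction of an unhindered aliphatic aldehyde; it installs C10, C14 and C9 in one step, and the carbinol centre is destroyed in step 3.

**Step 3**
Reactants: 4
Product: 5, methyl (2Z,6E)-8-acetoxy-2-(bromomethyl)-6-methylocta-2,6-dienoate
Conditions: NBS, Me2S, CH2Cl2, 0 °C→rt
Reagents that add atoms: NBS, O=C1CCC(=O)N1Br
Why: Corey–Kim-type SN2′ bromination of a Baylis–Hillman alcohol, which gives the (Z)-2-(bromomethyl)enoate (chain cis to CH2Br, trans to CO2Me), i.e. the ring-cis C1=C10 geometry of the target.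

**Step 4**
Reactants: 5
Product: 6, methyl (2E,6E)-8-acetoxy-2-formyl-6-methylocta-2,6-dienoate (C9 aldehyde)
Conditions: NMO (4 equiv), MeCN, 4 Å MS, 0 °C→rt
Reagents that add atoms: N-methylmorpholine N-oxide, C[N+]1([O-])CCOCC1
Why: Ganem/Kornblum-type N-oxide oxidation of the primary allylic bromide; the geometry is retained and is also the thermodynamic one (alkyl cis to the smaller CHO).

**Step 5**
Reactants: 6; 7, allyl methoxymethyl ether
Product: 8, methyl (2E,6E)-8-acetoxy-2-[(1S,2S)-1-hydroxy-2-(methoxymethoxy)but-3-en-1-yl]-6-methylocta-2,6-dienoate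
Conditions: 7, s-BuLi, THF, −78 °C; (+)-Ipc2BOMe; BF3·OEt2; then 6, −78 °C; ethanolamine work-up
Reagents that add atoms: allyl methoxymethyl ether, C=CCOCOC
Why: Brown (Z)-γ-alkoxyallylboration: the chair transition state of the (Z)-γ-MOM-oxyallylborane gives the syn (threo) product, and the Ipc ligands from (−)-α-pinene direct re-face attack, setting C9 (S, free OH) and C8 (S, OMOM) together with the two oxygens already differentiated.

**Step 6**
Reactants: 8
Product: 9, methyl (2E,6E)-8-hydroxy-2-[(1S,2S)-1-hydroxy-2-(methoxymethoxy)but-3-en-1-yl]-6-methylocta-2,6-dienoate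
Conditions: K2CO3, MeOH, 0 °C
Reagents that add atoms: none
Why: Zemplén-type methanolysis of the primary allylic acetate; the C14 methyl ester is degenerate under methoxide and no stereocentre is base-labile.

**Step 7**
Reactants: 9
Product: 10, the C6 primary TBS ether of 9
Conditions: TBSCl (1.05 equiv), imidazole, CH2Cl2, −20→0 °C
Reagents that add atoms: TBSCl, CC(C)(C)[Si](C)(C)Cl
Why: Selective silylation of the primary allylic alcohol over the hindered secondary C9–OH.

**Step 8** (side branch)
Reactants: 11, methyl 2-(hydroxymethyl)acrylate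
Product: 12, methyl 2-[(tert-butyldimethylsilyloxy)methyl]acrylate
Conditions: TBSCl, imidazole, DMF, 0 °C→rt
Reagents that add atoms: TBSCl, CC(C)(C)[Si](C)(C)Cl
Why: Standard silyl protection of a primary alcohol.

**Step 9** (side branch)
Reactants: 12
Product: 13, 2-[(tert-butyldimethylsilyloxy)methyl]acrylic acid
Conditions: LiOH, THF/H2O, 0 °C
Reagents that add atoms: lithium hydroxide/water, [Li+].[OH-]
Why: Saponification of the methyl ester; the primary TBS ether survives cold LiOH.

**Step 10**
Reactants: 10; 13
Product: 14, the C9 ester of 10 with 13 [(1S,2S)-configured 2-(TBSO-methyl)acrylate]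
Conditions: 2,4,6-Cl3C6H2COCl, Et3N, THF; then 10, DMAP, toluene, rt
Reagents that add atoms: acid 13, C=C(CO[Si](C)(C)C(C)(C)C)C(=O)O
Why: Yamaguchi esterification of the only free hydroxyl; C–O is not broken, so C9 is retained.

**Step 11**
Reactants: 14
Product: 15, (5S,6S)-3-[(TBSO)methyl]-5-(methoxymethoxy)-6-[(2E,6E)-8-(TBSO)-1-methoxy-6-methyl-1-oxoocta-2,6-dien-2-yl]-5,6-dihydro-2H-pyran-2-one
Conditions: Grubbs II (10 mol %), toluene, 80 °C, 5 mM
Reagents that add atoms: none (ethylene lost)
Why: Ring-closing metathesis of an α-substituted acrylate with a monosubstituted vinyl group to a six-membered unsaturated lactone; the two trisubstituted alkenes are inert, and the ring fixes C8 cis to the C12 carbonyl across C7=C11.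

**Step 12**
Reactants: 15
Product: 16, the (5S,6S)-5-hydroxy lactone (MOM removed, both TBS ethers intact)
Conditions: Me2BBr, CH2Cl2, −78 °C; aq. NaHCO3
Reagents that add atoms: none
Why: Guindon acetal cleavage is selective for MOM at −78 °C; esters, the lactone and primary TBS ethers are untouched.

**Step 13**
Reactants: 16; 17, angelic acid
Product: 18, the (5S,6S)-5-O-angelate [(Z)-2-methylbut-2-enoate] of 16
Conditions: 17, 2,4,6-Cl3C6H2COCl, Et3N, toluene, rt; then 16, 75 °C (no DMAP)
Reagents that add atoms: angelic acid, C/C=C(/C)C(=O)O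
Why: Yamaguchi mixed-anhydride angeloylation without nucleophilic catalyst, the standard way to avoid Z→E isomerisation to the tiglate; C8 is acylated with retention.

**Step 14**
Reactants: 18
Product: 19, the bis-primary diol (C6–OH and C13–OH) of 18
Conditions: HF·pyridine, pyridine/THF, 0 °C→rt
Reagents that add atoms: none
Why: Buffered fluoride desilylation of two primary TBS ethers; the angelate, δ-lactone and methyl ester are stable.

**Step 15**
Reactants: 19
Product: 20, the (2E)-enal at C6 (C13–OH retained)
Conditions: MnO2 (15 equiv), CH2Cl2, rt, monitored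
Reagents that add atoms: none
Why: MnO2 oxidises the electron-rich geraniol-type allylic alcohol much faster than the electron-poor 2-(hydroxymethyl)enoate-type alcohol, without E/Z scrambling.

**Step 16**
Reactants: 20
Product: 21, (5S,6S)-5-angeloyloxy-3-(bromomethyl)-6-[(2E,6E)-1-methoxy-6-methyl-1,8-dioxoocta-2,6-dien-2-yl]-5,6-dihydro-2H-pyran-2-one
Conditions: Ms2O, i-Pr2NEt, CH2Cl2, −40 °C; LiBr, THF, −40→0 °C; used at once
Reagents that add atoms: lithium bromide, [Li+].[Br-]
Why: Mesylation/Finkelstein displacement of the primary allylic alcohol under near-neutral conditions that do not touch the enal (no phosphorus ylide chemistry).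

**Step 17**
Reactants: 21
Product: 22, polymatin A
Conditions: CrCl2 (10 equiv), degassed DMF/THF, rt, syringe-pump addition to 2 mM; aq. NH4Cl
Reagents that add atoms: none (H from work-up)
Why: Proposed new method: Nozaki–Hiyama allylation in which the ring-locked 2-(acyl)allyl-chromium (C8 held cis to C12) adds through C7 to the tethered enal via a chair transition state with the enal substituent equatorial (anti adduct, giving the trans 6,7 relationship) and anti to the pseudo-axial 5-angeloyloxy group (setting 7S relative to 8S), after which the C6 chromium alkoxide attacks the now α-methylene δ-lactone carbonyl, so that the favoured γ-lactone forms and 9-OH is released; the closest known reactions are CrCl2-mediated intramolecular 2-(alkoxycarbonyl)allylations that close ten-membered germacranolides with in-situ lactonisation, and Cr/Zn allylations with 3-(bromomethyl)furan-2(5H)-ones.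

## Compound list

1 | geranyl acetate | CC(C)=CCC/C(C)=C/COC(C)=O | starting material
2 | (4E)-6-acetoxy-4-methylhex-4-enal | O=CCC/C(C)=C/COC(C)=O | intermediate
3 | methyl acrylate | C=CC(=O)OC | starting material
4 | methyl (6E)-8-acetoxy-3-hydroxy-6-methyl-2-methylideneoct-6-enoate (racemic) | C=C(C(=O)OC)C(O)CC/C(C)=C/COC(C)=O | intermediate
5 | methyl (2Z,6E)-8-acetoxy-2-(bromomethyl)-6-methylocta-2,6-dienoate | BrC/C(C(=O)OC)=C\CC/C(C)=C/COC(C)=O | intermediate
6 | methyl (2E,6E)-8-acetoxy-2-formyl-6-methylocta-2,6-dienoate | O=C/C(C(=O)OC)=C\CC/C(C)=C/COC(C)=O | intermediate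
7 | allyl methoxymethyl ether | C=CCOCOC | starting material
8 | methyl (2E,6E)-8-acetoxy-2-[(1S,2S)-1-hydroxy-2-(methoxymethoxy)but-3-en-1-yl]-6-methylocta-2,6-dienoate | CC(=O)OC/C=C(\C)CC/C=C(/C(=O)OC)[C@H](O)[C@@H](OCOC)C=C | intermediate
9 | C6-alcohol of 8 | OC/C=C(\C)CC/C=C(/C(=O)OC)[C@H](O)[C@@H](OCOC)C=C | intermediate
10 | C6-OTBS ether of 9 | CC(C)(C)[Si](C)(C)OC/C=C(\C)CC/C=C(/C(=O)OC)[C@H](O)[C@@H](OCOC)C=C | intermediate
11 | methyl 2-(hydroxymethyl)acrylate | C=C(CO)C(=O)OC | starting material
12 | methyl 2-[(TBSO)methyl]acrylate | C=C(CO[Si](C)(C)C(C)(C)C)C(=O)OC | intermediate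
13 | 2-[(TBSO)methyl]acrylic acid | C=C(CO[Si](C)(C)C(C)(C)C)C(=O)O | intermediate
14 | C9 2-[(TBSO)methyl]acrylate ester of 10 | CC(C)(C)[Si](C)(C)OC/C=C(\C)CC/C=C(/C(=O)OC)[C@H](OC(=O)C(=C)CO[Si](C)(C)C(C)(C)C)[C@@H](OCOC)C=C | intermediate
15 | (5S,6S)-3-(TBSO-methyl)-5-(MOM-oxy)-6-alkenyl-5,6-dihydro-2H-pyran-2-one | CC(C)(C)[Si](C)(C)OC/C=C(\C)CC/C=C(/C(=O)OC)[C@@H]1OC(=O)C(CO[Si](C)(C)C(C)(C)C)=C[C@@H]1OCOC | intermediate
16 | (5S,6S)-5-hydroxy lactone | CC(C)(C)[Si](C)(C)OC/C=C(\C)CC/C=C(/C(=O)OC)[C@@H]1OC(=O)C(CO[Si](C)(C)C(C)(C)C)=C[C@@H]1O | intermediate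
17 | angelic acid | C/C=C(/C)C(=O)O | starting material
18 | (5S,6S)-5-angeloyloxy lactone, bis-TBS | CC(C)(C)[Si](C)(C)OC/C=C(\C)CC/C=C(/C(=O)OC)[C@@H]1OC(=O)C(CO[Si](C)(C)C(C)(C)C)=C[C@@H]1OC(=O)/C(C)=C\C | intermediate
19 | diol (C6-OH, C13-OH) | OC/C=C(\C)CC/C=C(/C(=O)OC)[C@@H]1OC(=O)C(CO)=C[C@@H]1OC(=O)/C(C)=C\C | intermediate
20 | enal, C13-OH | O=C/C=C(\C)CC/C=C(/C(=O)OC)[C@@H]1OC(=O)C(CO)=C[C@@H]1OC(=O)/C(C)=C\C | intermediate
21 | enal, C13 bromide (cyclisation precursor) | O=C/C=C(\C)CC/C=C(/C(=O)OC)[C@@H]1OC(=O)C(CBr)=C[C@@H]1OC(=O)/C(C)=C\C | intermediate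
22 | polymatin A (6R,7S,8S,9S; 8β-angeloyloxy-9α-hydroxy, trans-6,12-olide, 14-methyl ester) | C=C1C(=O)O[C@@H]2/C=C(\C)CC/C=C(/C(=O)OC)[C@H](O)[C@@H](OC(=O)/C(C)=C\C)[C@@H]12 | target

## Step count and risks

Total steps: 17. Longest linear sequence: 15 (steps 1–7 and 10–17 from geranyl acetate).

Steps most likely to fail:

1. **Step 17 (Cr macro-allylation / translactonization).** The allyl-chromium carries a pseudo-axial angelate at the δ-position, so reductive 1,4-elimination to an α-pyrone may outrun the slow ten-membered ring closure. Other risks are wrong-face delivery, oligomerisation and 8→9 acyl shift on the released alkoxide. Fallback: resequence the endgame so no acyloxy leaving group is present. Cyclise the C8-OMOM analogue (bromide made from 15 by the step 14–16 sequence), then TES-protect 9-OH, cleave MOM, angeloylate and desilylate (two extra steps).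

2. **Step 5 (alkoxyallylboration of the electrophilic 2-formyl-enoate 6, including its preparation in step 4).** The aldehyde may isomerise or dimerise, or the N-oxide oxidation may go SN2′. Fallback: change the C9–C10 disconnection. Convert aldehyde 2 to the (Z)-α-iodoenoate (iodo-Wittig) and couple it by a ligand-controlled Ni/Cr (NHK) reaction with (S)-2-(methoxymethoxy)but-3-enal to reach 8 directly.

3. **Step 13 (angeloylation of the hindered pseudo-axial allylic alcohol).** Slow acylation and partial isomerisation to the tiglate are both possible. Fallback: build the angelate on the substrate instead of transferring it. Acylate thermally with tert-butyl 2-methylacetoacetate (acyl-ketene, neutral), form the (E)-enol triflate, and reduce it with Pd/formate to the (Z)-2-methylbut-2-enoate.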